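## Retrosynthetic overview
1. Both spiroketal rings are made together in the last step. A 2-methyl-5-(3-hydroxyalkyl)furan is dearomatised by an enantioselective, interrupted hydrogenation: H2 across the MeC=CH bond sets C7'', and the C2''-OH captures the remaining enol ether to form spiro C5''.
2. The furyl carbinol is cut at C6'–C2''. An alkylzinc from a 3-(hex-5-enyl)phthalide adds to 3-(5-methylfuran-2-yl)propanal under asymmetric catalysis, which sets C2''(S).
3. The aldehyde comes from 2-methylfuran and acrolein by one conjugate Friedel–Crafts addition.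
4. The phthalide comes from 3,5-dimethoxybenzaldehyde by mono-bromination, catalytic asymmetric hexenyl addition (sets C3 R), then Br/Li exchange, CO2 and lactonisation.
5. Ring order: the phthalide lactone is closed first, the furan is carried as latent ring B, and spiroketal rings B and A form last in one operation.

Assumptions:
- Locants are C3 for the phthalide carbon, C1'–C6' for the hexyl chain, and C2''/C5''/C7'' for the spiroketal.
- A one-flask sequence counts as one step. Returning unconverted material to the same conditions does not count as a new step.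
- The ligand antipode in step 6 is assigned by analogy with 2-alkylfurans and would be confirmed on a model furan. Both antipodes are accessible.

## Route

Step 1
Reactants: 1 3,5-dimethoxybenzaldehyde
Product: 2 2-bromo-3,5-dimethoxybenzaldehyde
Conditions: NBS (1.05 equiv), MeCN, 0 °C → rt, 2 h
Reagents that add atoms: N-bromosuccinimide, O=C1CCC(=O)N1Br
Why: Electrophilic aromatic bromination; C2 (= C6) is para to one OMe, ortho to the other and less hindered than C4, so the symmetric ring is mono-brominated at the carbon that will carry the lactone carbonyl, and no stereocentre is formed.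

Step 2
Reactants: 2 2-bromo-3,5-dimethoxybenzaldehyde; 3 6-bromohex-1-ene
Product: 6 (R)-1-(2-bromo-3,5-dimethoxyphenyl)hept-6-en-1-ol, via hex-5-en-1-ylmagnesium bromide 4 (not isolated), via hex-5-en-1-yltitanium triisopropoxide 5 (not isolated)
Conditions: 3, Mg, Et2O, reflux; Ti(OiPr)4 (excess), CH2Cl2, −78 °C; slow addition to 2, (R)-3-(3,5-diphenylphenyl)-H8-BINOL (3 mol %), CH2Cl2, 0 °C; 1 M HCl
Reagents that add atoms: none
Why: Catalytic asymmetric alkylation of an aryl aldehyde with a Grignard-derived alkyltitanium under a BINOLate–Ti catalyst; the (R)-ligand series delivers alkyl to the Re face of ArCHO and gives the (R)-carbinol (about 90–95% ee expected), and the non-basic RTi(OiPr)3 leaves the ArBr untouched.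

Step 3
Reactants: 6 (R)-1-(2-bromo-3,5-dimethoxyphenyl)hept-6-en-1-ol
Product: 9 (R)-3-(hex-5-en-1-yl)-5,7-dimethoxyisobenzofuran-1(3H)-one, via O,C-dilithio species 7 (not isolated), via (R)-2-(1-hydroxyhept-6-en-1-yl)-4,6-dimethoxybenzoic acid 8 (not isolated)
Conditions: n-BuLi (2.2 equiv), THF, −78 °C; CO2 (g), −78 °C → rt; 2 M HCl, rt
Reagents that add atoms: carbon dioxide, O=C=O
Why: Bromine–lithium exchange, carboxylation and spontaneous γ-lactonisation; the benzylic C–O bond is never broken so C3 stays (R), and the isolated terminal alkene is inert at −78 °C.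

Step 4
Reactants: 10 2-methylfuran; 11 acrolein
Product: 12 3-(5-methylfuran-2-yl)propanal
Conditions: 10 (2 equiv), AcOH (10 mol %), hydroquinone (0.5 mol %), 40 °C, 16 h; distil
Reagents that add atoms: none
Why: Acid-catalysed Friedel–Crafts conjugate addition; the only free α-position (C5) of the π-rich furan attacks the β-carbon of the activated enal, and no stereocentre is formed.

Step 5
Reactants: 9 (R)-3-(hex-5-en-1-yl)-5,7-dimethoxyisobenzofuran-1(3H)-one; 12 3-(5-methylfuran-2-yl)propanal
Product: 16 (R)-3-[(S)-7-hydroxy-9-(5-methylfuran-2-yl)nonyl]-5,7-dimethoxyisobenzofuran-1(3H)-one, via alkyl(diethyl)borane 13 (not isolated), via dialkylzinc 14 (not isolated), via alkyl(trimethylsilylmethyl)zinc 15 (not isolated)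
Conditions: Et2BH (from Et3B + BH3·SMe2, 1.05 equiv), Et2O, 0 °C → rt, evaporate; Et2Zn (neat), 0 °C, 30 min, evaporate; (Me3SiCH2)2Zn (0.5 equiv), Et2O; 12 (0.75 equiv), Ti(OiPr)4 (0.6 equiv), (1R,2R)-1,2-bis(trifluoromethanesulfonamido)cyclohexane (8 mol %), −20 °C, 24 h; cold 1 M HCl
Reagents that add atoms: none
Why: Anti-Markovnikov hydroboration, boron–zinc exchange and Ti–bis(sulfonamide)-catalysed asymmetric alkylzinc addition; the (R,R)-ligand directs the alkyl group to the Si face of the aliphatic aldehyde and gives C2''(S) (dr about 95:5), Me3SiCH2 is a non-transferable group so little of 9 is wasted, and lactone and furan tolerate R2Zn.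

Step 6
Reactants: 16 (R)-3-[(S)-7-hydroxy-9-(5-methylfuran-2-yl)nonyl]-5,7-dimethoxyisobenzofuran-1(3H)-one
Product: 19 (3R)-5,7-dimethoxy-3-{6-[(2S,5R,7S)-7-methyl-1,6-dioxaspiro[4.4]nonan-2-yl]hexyl}isobenzofuran-1(3H)-one, via (R)-3-{(S)-7-hydroxy-9-[(S)-5-methyl-4,5-dihydrofuran-2-yl]nonyl}-5,7-dimethoxyisobenzofuran-1(3H)-one 17 (not isolated), via (3R)-5,7-dimethoxy-3-{6-[(2S,5S,7S)-7-methyl-1,6-dioxaspiro[4.4]nonan-2-yl]hexyl}isobenzofuran-1(3H)-one 18 (not isolated)
Conditions: [Ir(cod)(L*)]BArF (3 mol %; L* = di-tert-butylphosphinite of enantiopure 2-phenyl-5,6,7,8-tetrahydroquinolin-8-ol), H2 (80 bar), CH2Cl2, 40 °C, 24 h; vent; CSA (5 mol %), rt, 1 h; Et3N; HPLC; the fraction that still holds 18 goes back, as eluted, into CSA/CH2Cl2 (rt) and is separated again (2–3 cycles)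
Reagents that add atoms: none
Why: Proposed new method: cationic Ir–N,P dihydrides hydrogenate alkylfurans enantioselectively, and the dearomatising first H2 addition is slow and stereodetermining; here it should occur at the less hindered MeC=CH bond, with the face fixed by the quadrant rule for trisubstituted olefins (the lone vinylic H takes the hindered quadrant, so no Me/alkyl discrimination is needed for facial control), giving the (S)-enol ether 17; the Ir–H species formed under H2 are strong Brønsted acids, so 17 is protonated at C9'' and the tertiary oxocarbenium ion is trapped 5-exo by the C2''-OH faster than a second hydrogenation, which stops the reduction at the spiroketal; addition to the other furan C=C gives only a constitutionally different, separable tetrahydrofuran alcohol and not a C7'' epimer; trapping occurs on both faces of the oxocarbenium ion, so the (5S) Z,Z spiroketal 18 forms beside 19, and under CSA 18 re-opens to the same ion and re-closes to 19, the E,E isomer in which each alkyl group is anti to the oxygen of the other ring; the equilibrium lies near 1:1, so 18 is consumed only by separating it and returning it to the acid, and minor diastereomers from steps 2 and 5 are removed in the same separation; closest known reaction types: hydrogenative conversion of 3-(2-furyl)propanols into 1,6-dioxaspiro[4.4]nonanes over Ni or Pd, Ir–pyridine-phosphinite asymmetric hydrogenation of furans, and acid equilibration of 5,5-spiroketals.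

## Compound list
1 | 3,5-dimethoxybenzaldehyde | COc1cc(C=O)cc(OC)c1 | starting material
2 | 2-bromo-3,5-dimethoxybenzaldehyde | COc1cc(OC)c(Br)c(C=O)c1 | intermediate
3 | 6-bromohex-1-ene | C=CCCCCBr | starting material
4 | hex-5-en-1-ylmagnesium bromide | C=CCCCC[Mg]Br | intermediate
5 | hex-5-en-1-yltitanium triisopropoxide | C=CCCCC[Ti](OC(C)C)(OC(C)C)OC(C)C | intermediate
6 | (R)-1-(2-bromo-3,5-dimethoxyphenyl)hept-6-en-1-ol | COc1cc(OC)c(Br)c(c1)[C@@H](CCCCC=C)O | intermediate
7 | lithium (R)-1-(2-lithio-3,5-dimethoxyphenyl)hept-6-en-1-olate | COc1cc(OC)c([Li])c(c1)[C@@H](CCCCC=C)O[Li] | intermediate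
8 | (R)-2-(1-hydroxyhept-6-en-1-yl)-4,6-dimethoxybenzoic acid | COc1cc(OC)c(C(=O)O)c(c1)[C@@H](CCCCC=C)O | intermediate
9 | (R)-3-(hex-5-en-1-yl)-5,7-dimethoxyisobenzofuran-1(3H)-one | COc1cc(OC)c2c(c1)[C@@H](CCCCC=C)OC2=O | intermediate
10 | 2-methylfuran | Cc1ccco1 | starting material
11 | acrolein | C=CC=O | starting material
12 | 3-(5-methylfuran-2-yl)propanal | Cc1ccc(CCC=O)o1 | intermediate
13 | (R)-3-[6-(diethylboranyl)hexyl]-5,7-dimethoxyisobenzofuran-1(3H)-one | COc1cc(OC)c2c(c1)[C@@H](CCCCCCB(CC)CC)OC2=O | intermediate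
14 | bis{6-[(R)-4,6-dimethoxy-3-oxo-1,3-dihydroisobenzofuran-1-yl]hexyl}zinc | COc1cc(OC)c2c(c1)[C@@H](CCCCCC[Zn]CCCCCC[C@H]1OC(=O)c3c1cc(OC)cc3OC)OC2=O | intermediate
15 | {6-[(R)-4,6-dimethoxy-3-oxo-1,3-dihydroisobenzofuran-1-yl]hexyl}(trimethylsilylmethyl)zinc | COc1cc(OC)c2c(c1)[C@@H](CCCCCC[Zn]C[Si](C)(C)C)OC2=O | intermediate
16 | (R)-3-[(S)-7-hydroxy-9-(5-methylfuran-2-yl)nonyl]-5,7-dimethoxyisobenzofuran-1(3H)-one | COc1cc(OC)c2c(c1)[C@@H](CCCCCC[C@H](O)CCc1ccc(C)o1)OC2=O | intermediate
17 | (R)-3-{(S)-7-hydroxy-9-[(S)-5-methyl-4,5-dihydrofuran-2-yl]nonyl}-5,7-dimethoxyisobenzofuran-1(3H)-one | COc1cc(OC)c2c(c1)[C@@H](CCCCCC[C@H](O)CCC1=CC[C@H](C)O1)OC2=O | intermediate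
18 | (3R)-5,7-dimethoxy-3-{6-[(2S,5S,7S)-7-methyl-1,6-dioxaspiro[4.4]nonan-2-yl]hexyl}isobenzofuran-1(3H)-one (C5'' epimer, Z,Z) | COc1cc(OC)c2c(c1)[C@@H](CCCCCC[C@H]1CC[C@]3(CC[C@H](C)O3)O1)OC2=O | intermediate
19 | (3R)-5,7-dimethoxy-3-{6-[(2S,5R,7S)-7-methyl-1,6-dioxaspiro[4.4]nonan-2-yl]hexyl}isobenzofuran-1(3H)-one | COc1cc(OC)c2c(c1)[C@@H](CCCCCC[C@H]1CC[C@@]3(CC[C@H](C)O3)O1)OC2=O | target

## Step count and risk
Total steps: 6. Longest linear sequence: 5 (steps 1, 2, 3, 5, 6).

**Step 6 (highest risk).** The risks are sluggish reduction of a 2,5-dialkylfuran, the choice of furan C=C, over-reduction, and unproven selectivity at C7''. The fallback sets out from 16 and comes back to the route at 19. It replaces hydrogenative dearomatisation with hydrolytic dearomatisation followed by biocatalysis. Heating 16 in AcOH/H2O with catalytic H2SO4 (or 1 M HCl–THF, 70 °C) opens the furan to (R)-3-[(S)-7-hydroxy-10,13-dioxotetradecyl]-5,7-dimethoxyisobenzofuran-1(3H)-one F1. A Prelog-selective alcohol dehydrogenase (NAD+, i-PrOH, pH 7 buffer, 30 °C) reduces only the methyl ketone. This gives (R)-3-[(7S,13S)-7,13-dihydroxy-10-oxotetradecyl]-5,7-dimethoxyisobenzofuran-1(3H)-one F2. Catalytic CSA in CH2Cl2 closes F2 to 19. The C5'' epimer 18 that forms beside it is equilibrated, separated and returned to the acid as in step 6.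

**Step 5.** The risks are an incomplete B/Zn exchange, the cost of the zinc reagent, and the diastereomer ratio. The fallback sets out from 12 and 9 and comes back to the route at 16. The stereocentre is set by enzymatic resolution and the C–C bond by olefin metathesis.
Vinylmagnesium bromide adds to 12 to give racemic 5-(5-methylfuran-2-yl)pent-1-en-3-ol F3. Lipase resolution (CAL-B, vinyl acetate, MTBE, about 55% conversion) leaves (R)-5-(5-methylfuran-2-yl)pent-1-en-3-ol F4. The other enantiomer is removed as (S)-5-(5-methylfuran-2-yl)pent-1-en-3-yl acetate F5.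
Cross-metathesis of F4 (secondary allylic alcohol, type II) with 9 (type I) uses Hoveyda–Grubbs II in CH2Cl2 at 40 °C. It gives (R)-3-[(R,E)-7-hydroxy-9-(5-methylfuran-2-yl)non-5-en-1-yl]-5,7-dimethoxyisobenzofuran-1(3H)-one F6. Diimide (2-nitrobenzenesulfonyl hydrazide, Et3N) saturates only the chain C=C and gives 16. The descriptor changes from R to S through CIP priorities only.

**Step 2.** The risks are an eroded ee with the ortho-bromo aldehyde and traces of cyclised Grignard reagent. The fallback sets out from 2 and 4 and comes back to the route at 6. Asymmetric addition is replaced by asymmetric ketone reduction. Uncatalysed addition of 4 to 2 (Et2O, 0 °C; 1 M HCl) gives racemic 1-(2-bromo-3,5-dimethoxyphenyl)hept-6-en-1-ol F7. Dess–Martin oxidation gives 1-(2-bromo-3,5-dimethoxyphenyl)hept-6-en-1-one F8. Noyori transfer hydrogenation (RuCl[(R,R)-TsDPEN](p-cymene), HCO2H/Et3N) then gives (R)-6 without touching the alkene or the ArBr.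

## Further compounds
F1 | step 6 | (R)-3-[(S)-7-hydroxy-10,13-dioxotetradecyl]-5,7-dimethoxyisobenzofuran-1(3H)-one | COc1cc(OC)c2c(c1)[C@@H](CCCCCC[C@H](O)CCC(=O)CCC(C)=O)OC2=O
F2 | step 6 | (R)-3-[(7S,13S)-7,13-dihydroxy-10-oxotetradecyl]-5,7-dimethoxyisobenzofuran-1(3H)-one | COc1cc(OC)c2c(c1)[C@@H](CCCCCC[C@H](O)CCC(=O)CC[C@H](C)O)OC2=O
F3 | step 5 | rac-5-(5-methylfuran-2-yl)pent-1-en-3-ol | C=CC(O)CCc1ccc(C)o1
F4 | step 5 | (R)-5-(5-methylfuran-2-yl)pent-1-en-3-ol | C=C[C@H](O)CCc1ccc(C)o1
F5 | step 5 | (S)-5-(5-methylfuran-2-yl)pent-1-en-3-yl acetate | C=C[C@@H](OC(C)=O)CCc1ccc(C)o1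
F6 | step 5 | (R)-3-[(R,E)-7-hydroxy-9-(5-methylfuran-2-yl)non-5-en-1-yl]-5,7-dimethoxyisobenzofuran-1(3H)-one | COc1cc(OC)c2c(c1)[C@@H](CCCC/C=C/[C@H](O)CCc1ccc(C)o1)OC2=O
F7 | step 2 | rac-1-(2-bromo-3,5-dimethoxyphenyl)hept-6-en-1-ol | COc1cc(OC)c(Br)c(c1)C(O)CCCCC=C
F8 | step 2 | 1-(2-bromo-3,5-dimethoxyphenyl)hept-6-en-1-one | COc1cc(OC)c(Br)c(c1)C(=O)CCCCC=C
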